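**Strategy.** Ring B is disconnected into an aryl ynol ether and 3-methylcyclobutenone. The feature used is that ring B carries the ether oxygen on C1' and the (S)-side chain on the neighbouring C6', with methyl on C3': C1' and C6' are the two alkyne carbons, and C2' to C5' are the four ring carbons of the cyclobutenone. One heating step forms C5'–C6' and C1'–C2', closes ring B and leaves only a removable hydroxyl on C5'. The precursor is the MOM-protected ring A phenol whose C3 oxygen carries the alkyne with the propargylic (S)-centre in place. One citronellal-derived dibromoalkene supplies both stereocentres, ring A arising from it by a Dötz benzannulation.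

Key step: step 11

Atom labels: ring A is the phenol ring (C1 side chain, C3 ether oxygen, C4 methyl, C6 hydroxyl); ring B is the second ring (C1' ether oxygen, C3' methyl, C5' the carbon that is deoxygenated, C6' side chain).
Assumption: commercial (S)-citronellal of high enantiomeric purity is used, since it is the only source of both stereocentres.

**Route**

Step 1
Reactants: 1 (3S)-3,7-dimethyloct-6-enal, (S)-citronellal
Product: 3 (2S)-2,6-dimethylhept-5-enal, via enamine 2 (not isolated)
Conditions: morpholine (1.0 equiv), 4 Å MS, toluene, rt; filter, concentrate; then CuCl (10 mol %), O2 (1 atm), MeCN, 0 °C to rt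
Reagents that add atoms: dioxygen, O=O; morpholine, C1COCCN1 (retained only in intermediate 2)
Why: Enamine formation followed by copper-catalysed aerobic oxidative cleavage of the enamine C=C bond removes C1 of citronellal as N-formylmorpholine; the electron-rich enamine should react far faster than the trisubstituted alkene, and the stereocentre, which only becomes the α-carbon in the product, is not touched under these neutral conditions (free amine must be absent in the second stage so that 3 is not degraded further).

Step 2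
Reactants: 3 (2S)-2,6-dimethylhept-5-enal
Product: 4 (3S)-1,1-dibromo-3,7-dimethylocta-1,6-diene
Conditions: CBr4, PPh3, Zn, CH2Cl2, rt; then 3, 0 °C to rt
Reagents that add atoms: carbon tetrabromide, BrC(Br)(Br)Br
Why: Corey–Fuchs (Ramirez) dibromoolefination with the non-basic ylide Ph3P=CBr2 converts the aldehyde without enolization, so the α-stereocentre is retained; zinc keeps the medium free of bromophosphonium species and HBr that could add to the alkene.

Step 3
Reactants: 4 (3S)-1,1-dibromo-3,7-dimethylocta-1,6-diene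
Product: 5 (3S)-3,7-dimethyloct-6-en-1-yne
Conditions: n-BuLi (2.1 equiv), THF, −78 °C to 0 °C; then H2O
Reagents that add atoms: none
Why: Second stage of the Corey–Fuchs sequence: Br/Li exchange, α-elimination and 1,2-hydride shift (Fritsch–Buttenberg–Wiechell rearrangement) give the lithium acetylide, which is protonated on work-up; the propargylic C–H is not acidic enough to be removed at low temperature.

Step 4
Reactants: 6 2-bromopropene; 7 hexacarbonylchromium, Cr(CO)6
Product: 10 pentacarbonyl(1-methoxy-2-methylprop-2-en-1-ylidene)chromium, via isopropenyllithium 8 (not isolated), via acyl chromate 9 (not isolated)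
Conditions: t-BuLi (2 equiv), Et2O, −78 °C; Cr(CO)6, Et2O, 0 °C to rt; then Me3OBF4, CH2Cl2, 0 °C
Reagents that add atoms: trimethyloxonium tetrafluoroborate, C[O+](C)C.F[B-](F)(F)F
Why: Fischer carbene synthesis: the vinyllithium adds to a carbonyl ligand of Cr(CO)6 and the resulting acyl chromate is O-methylated by the Meerwein salt.

Step 5
Reactants: 5 (3S)-3,7-dimethyloct-6-en-1-yne; 10 pentacarbonyl(1-methoxy-2-methylprop-2-en-1-ylidene)chromium
Product: 12 4-methoxy-5-methyl-2-[(2S)-6-methylhept-5-en-2-yl]phenol, via chromium complex 11 (not isolated)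
Conditions: THF, 50 °C; then air, Et2O, rt
Reagents that add atoms: none
Why: Dötz benzannulation (alkyne insertion, CO insertion, six-electron electrocyclization, tautomerization): a terminal alkyne places its substituent next to the carbon derived from CO, so the free hydroxyl should end at C6 beside the side chain and the methoxy group at C3 beside methyl, which differentiates the two ring A oxygens by construction; the neutral conditions leave the propargylic centre untouched.

Step 6
Reactants: 12 4-methoxy-5-methyl-2-[(2S)-6-methylhept-5-en-2-yl]phenol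
Product: 13 1-methoxy-4-(methoxymethoxy)-2-methyl-5-[(2S)-6-methylhept-5-en-2-yl]benzene
Conditions: NaH, MOMCl, DMF, 0 °C to rt
Reagents that add atoms: chloromethyl methyl ether, COCCl
Why: Williamson O-alkylation of the sodium phenoxide with MOMCl protects the only free hydroxyl (on C6).

Step 7
Reactants: 13 1-methoxy-4-(methoxymethoxy)-2-methyl-5-[(2S)-6-methylhept-5-en-2-yl]benzene
Product: 14 4-(methoxymethoxy)-2-methyl-5-[(2S)-6-methylhept-5-en-2-yl]phenol
Conditions: EtSH, NaH (gives NaSEt), DMF, 120 °C; then aq. NH4Cl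
Reagents that add atoms: none
Why: SN2 demethylation of the aryl methyl ether by ethanethiolate, a standard way to unmask phenols in this terpenoid series, frees the C3 hydroxyl; the MOM acetal and the isolated alkene are expected to be inert to thiolate and base.

Step 8
Reactants: 14 4-(methoxymethoxy)-2-methyl-5-[(2S)-6-methylhept-5-en-2-yl]phenol; 4 (3S)-1,1-dibromo-3,7-dimethylocta-1,6-diene
Product: 16 1-{[(3S)-3,7-dimethyloct-6-en-1-yn-1-yl]oxy}-4-(methoxymethoxy)-2-methyl-5-[(2S)-6-methylhept-5-en-2-yl]benzene, via bromo enol ether 15 (not isolated)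
Conditions: CuI (10 mol %), 2,2'-bipyridine (20 mol %), K3PO4, toluene, 110 °C; then t-BuOK, 1,4-dioxane, rt
Reagents that add atoms: none
Why: Copper-catalysed Ullmann-type C–O coupling of the phenol with the less hindered C–Br bond of the gem-dibromoalkene (the one trans to the alkyl group) gives the (Z)-bromo enol ether, whose vinylic hydrogen is anti to bromine and is removed in an E2 dehydrobromination; the allylic, later propargylic, C–H is not acidic under these conditions, so the stereocentre is kept.

Step 9
Reactants: 17 propyne; 18 trichloroacetyl chloride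
Product: 20 4,4-dichloro-3-methylcyclobut-2-en-1-one, via dichloroketene 19 (not isolated)
Conditions: Zn–Cu couple, Et2O/DME, 0 °C to rt, dry-ice condenser
Reagents that add atoms: none
Why: (2+2) Cycloaddition of dichloroketene, generated by zinc dechlorination of the acid chloride, to the alkyne; the ketene carbonyl carbon bonds to the unsubstituted alkyne carbon, which places methyl at C3 of the cyclobutenone.

Step 10
Reactants: 20 4,4-dichloro-3-methylcyclobut-2-en-1-one
Product: 21 3-methylcyclobut-2-en-1-one
Conditions: Zn, AcOH, TMEDA, EtOH, 0 °C to rt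
Reagents that add atoms: none
Why: Reductive dechlorination with zinc in buffered acetic acid, the standard access to 3-substituted cyclobutenones from their 4,4-dichloro precursors; the volatile product is handled as a solution.

Step 11
Reactants: 16 1-{[(3S)-3,7-dimethyloct-6-en-1-yn-1-yl]oxy}-4-(methoxymethoxy)-2-methyl-5-[(2S)-6-methylhept-5-en-2-yl]benzene; 21 3-methylcyclobut-2-en-1-one
Product: 26 3-{4-(methoxymethoxy)-2-methyl-5-[(2S)-6-methylhept-5-en-2-yl]phenoxy}-5-methyl-2-[(2S)-6-methylhept-5-en-2-yl]phenol, via vinylketene 22 (not isolated), via vinylcyclobutenone 23 (not isolated), via dienylketene 24 (not isolated), via cyclohexadienone 25 (not isolated)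
Conditions: 21 (2 equiv), toluene, sealed tube, 80 °C then 110 °C; then K2CO3, MeOH, rt
Reagents that add atoms: none
Why: Heating opens 21 by a conrotatory four-electron electrocyclic reaction to vinylketene 22, which adds to the ynol ether in a regioselective (2+2) cycloaddition: the nucleophilic, chain-bearing alkyne carbon (future C6') attacks the ketene carbonyl carbon (future C5') and the oxygen-bearing carbon (future C1') bonds to the ketene α-carbon (future C2'), giving 23. A second four-electron opening of 23 gives dienylketene 24, and ring B is closed by a disrotatory six-electron electrocyclization that rejoins C5' to C4' (the bond first broken in 21), after which tautomerization of 25 gives the phenol. The closest known reaction type is the Danheiser benzannulation of cyclobutenones with alkoxy- and silyloxyalkynes. No stereocentre is created, and the propargylic (S)-centre is not involved because every stage is a neutral pericyclic process. The selectivity needed is the regiochemistry of the cycloaddition, secured by the donor oxygen that polarizes the alkyne so that C6' is its nucleophilic end; an aryl ether has no retro-ene fragmentation path, so it should tolerate the heating. Any aryl ester formed from 26 and excess ketene is cleaved by the K2CO3/MeOH treatment.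

Step 12
Reactants: 26 3-{4-(methoxymethoxy)-2-methyl-5-[(2S)-6-methylhept-5-en-2-yl]phenoxy}-5-methyl-2-[(2S)-6-methylhept-5-en-2-yl]phenol
Product: 27 3-{4-(methoxymethoxy)-2-methyl-5-[(2S)-6-methylhept-5-en-2-yl]phenoxy}-5-methyl-2-[(2S)-6-methylhept-5-en-2-yl]phenyl trifluoromethanesulfonate
Conditions: Tf2O, pyridine, CH2Cl2, 0 °C
Reagents that add atoms: trifluoromethanesulfonic anhydride, O=S(=O)(OS(=O)(=O)C(F)(F)F)C(F)(F)F
Why: O-Sulfonylation of the C5' phenol; pyridine buffers the medium so that the MOM acetal and the alkenes survive.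

Step 13
Reactants: 27 the C5' triflate
Product: 28 1-(methoxymethoxy)-5-methyl-2-[(2S)-6-methylhept-5-en-2-yl]-4-{5-methyl-2-[(2S)-6-methylhept-5-en-2-yl]phenoxy}benzene
Conditions: Pd(OAc)2 (5 mol %), dppp (5 mol %), Et3N, HCO2H, DMF, 70 °C
Reagents that add atoms: none
Why: Palladium-catalysed hydrogenolysis of an aryl triflate with formate as hydride source (oxidative addition to zerovalent palladium, decarboxylation of the formate complex, reductive elimination); the chelating bisphosphine copes with the ortho-substituted triflate, and the alkenes, diaryl ether and acetal are inert.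

Step 14
Reactants: 28 the MOM ether of the target
Product: 29 5-methyl-2-[(2S)-6-methylhept-5-en-2-yl]-4-{5-methyl-2-[(2S)-6-methylhept-5-en-2-yl]phenoxy}phenol (target)
Conditions: HCl (0.5 M), MeOH, rt
Reagents that add atoms: none
Why: Acid-catalysed transacetalization to methanol removes the MOM group; dilute acid at room temperature should leave the two trisubstituted alkenes alone, and neither can cyclize onto the phenol through a favourable ring size.

**Compound list** (Ar = 4-(methoxymethoxy)-2-methyl-5-[(2S)-6-methylhept-5-en-2-yl]phenyl)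

1 | (3S)-3,7-dimethyloct-6-enal, (S)-citronellal | CC(C)=CCC[C@H](C)CC=O | starting material
2 | 4-[(1E,3S)-3,7-dimethylocta-1,6-dien-1-yl]morpholine | CC(C)=CCC[C@H](C)/C=C/N1CCOCC1 | intermediate
3 | (2S)-2,6-dimethylhept-5-enal | CC(C)=CCC[C@H](C)C=O | intermediate
4 | (3S)-1,1-dibromo-3,7-dimethylocta-1,6-diene | CC(C)=CCC[C@H](C)C=C(Br)Br | intermediate
5 | (3S)-3,7-dimethyloct-6-en-1-yne | CC(C)=CCC[C@H](C)C#C | intermediate
6 | 2-bromopropene | CC(Br)=C | starting material
7 | hexacarbonylchromium, Cr(CO)6 | O=C=[Cr](=C=O)(=C=O)(=C=O)(=C=O)=C=O | starting material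
8 | prop-1-en-2-yllithium | [Li]C(C)=C | intermediate
9 | lithium pentacarbonyl(2-methylprop-2-enoyl)chromate | [Li+].[O-]C(C(C)=C)=[Cr](=C=O)(=C=O)(=C=O)(=C=O)=C=O | intermediate
10 | pentacarbonyl(1-methoxy-2-methylprop-2-en-1-ylidene)chromium | COC(C(C)=C)=[Cr](=C=O)(=C=O)(=C=O)(=C=O)=C=O | intermediate
11 | tricarbonylchromium η6-arene complex of 12 (written as its components) | CC(C)=CCC[C@H](C)c1cc(OC)c(C)cc1O.[Cr].[C-]#[O+].[C-]#[O+].[C-]#[O+] | intermediate
12 | 4-methoxy-5-methyl-2-[(2S)-6-methylhept-5-en-2-yl]phenol | CC(C)=CCC[C@H](C)c1cc(OC)c(C)cc1O | intermediate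
13 | 1-methoxy-4-(methoxymethoxy)-2-methyl-5-[(2S)-6-methylhept-5-en-2-yl]benzene | CC(C)=CCC[C@H](C)c1cc(OC)c(C)cc1OCOC | intermediate
14 | 4-(methoxymethoxy)-2-methyl-5-[(2S)-6-methylhept-5-en-2-yl]phenol | CC(C)=CCC[C@H](C)c1cc(O)c(C)cc1OCOC | intermediate
15 | 1-{[(1Z,3S)-1-bromo-3,7-dimethylocta-1,6-dien-1-yl]oxy}-4-(methoxymethoxy)-2-methyl-5-[(2S)-6-methylhept-5-en-2-yl]benzene | CC(C)=CCC[C@H](C)c1cc(O/C(Br)=C/[C@@H](C)CCC=C(C)C)c(C)cc1OCOC | intermediate
16 | 1-{[(3S)-3,7-dimethyloct-6-en-1-yn-1-yl]oxy}-4-(methoxymethoxy)-2-methyl-5-[(2S)-6-methylhept-5-en-2-yl]benzene | CC(C)=CCC[C@H](C)c1cc(OC#C[C@@H](C)CCC=C(C)C)c(C)cc1OCOC | intermediate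
17 | propyne | CC#C | starting material
18 | trichloroacetyl chloride | O=C(Cl)C(Cl)(Cl)Cl | starting material
19 | dichloroketene | ClC(Cl)=C=O | intermediate
20 | 4,4-dichloro-3-methylcyclobut-2-en-1-one | CC1=CC(=O)C1(Cl)Cl | intermediate
21 | 3-methylcyclobut-2-en-1-one | CC1=CC(=O)C1 | intermediate
22 | 3-methylbuta-1,3-dien-1-one | C=C(C)C=C=O | intermediate
23 | 3-(ArO)-2-[(2S)-6-methylhept-5-en-2-yl]-4-(prop-1-en-2-yl)cyclobut-2-en-1-one (C4 epimers) | CC(C)=CCC[C@H](C)c1cc(OC2=C([C@@H](C)CCC=C(C)C)C(=O)C2C(C)=C)c(C)cc1OCOC | intermediate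
24 | 3-(ArO)-5-methyl-2-[(2S)-6-methylhept-5-en-2-yl]hexa-1,3,5-trien-1-one | CC(C)=CCC[C@H](C)c1cc(OC(=CC(C)=C)C(=C=O)[C@@H](C)CCC=C(C)C)c(C)cc1OCOC | intermediate
25 | 3-(ArO)-5-methyl-2-[(2S)-6-methylhept-5-en-2-yl]cyclohexa-2,4-dien-1-one | CC(C)=CCC[C@H](C)c1cc(OC2=C([C@@H](C)CCC=C(C)C)C(=O)CC(C)=C2)c(C)cc1OCOC | intermediate
26 | 3-(ArO)-5-methyl-2-[(2S)-6-methylhept-5-en-2-yl]phenol | CC(C)=CCC[C@H](C)c1cc(Oc2cc(C)cc(O)c2[C@@H](C)CCC=C(C)C)c(C)cc1OCOC | intermediate
27 | 3-(ArO)-5-methyl-2-[(2S)-6-methylhept-5-en-2-yl]phenyl trifluoromethanesulfonate | CC(C)=CCC[C@H](C)c1cc(Oc2cc(C)cc(OS(=O)(=O)C(F)(F)F)c2[C@@H](C)CCC=C(C)C)c(C)cc1OCOC | intermediate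
28 | 1-(methoxymethoxy)-5-methyl-2-[(2S)-6-methylhept-5-en-2-yl]-4-{5-methyl-2-[(2S)-6-methylhept-5-en-2-yl]phenoxy}benzene | CC(C)=CCC[C@H](C)c1cc(Oc2cc(C)ccc2[C@@H](C)CCC=C(C)C)c(C)cc1OCOC | intermediate
29 | 5-methyl-2-[(2S)-6-methylhept-5-en-2-yl]-4-{5-methyl-2-[(2S)-6-methylhept-5-en-2-yl]phenoxy}phenol | CC(C)=CCC[C@H](C)c1cc(Oc2cc(C)ccc2[C@@H](C)CCC=C(C)C)c(C)cc1O | target

**Totals**

Total step count: 14.
Longest linear sequence: 11 steps (1, 2, 3, 5, 6, 7, 8, 11, 12, 13, 14).

**Steps most likely to fail**

Step 11. The aryloxy alkyne is less nucleophilic than alkoxy or silyloxy alkynes, so ketene dimerization or acylation of the product phenol may outrun the cycloaddition at the temperature needed to open the cyclobutenone. The fallback sets out from 16 and generates the same vinylketene at room temperature by a photochemical Wolff rearrangement. Commercial 3-methylbut-3-en-2-one (CC(=C)C(C)=O) is trifluoroacetylated (LiN(SiMe3)2, CF3CO2CH2CF3, THF, −78 °C) to 1,1,1-trifluoro-5-methylhex-5-ene-2,4-dione F1. Diazo transfer with loss of the trifluoroacetyl group (MsN3, Et3N, MeCN/H2O) gives 1-diazo-3-methylbut-3-en-2-one F2. Irradiation of F2 with 16 (300 nm, CH2Cl2, rt), followed by warming in toluene to complete the electrocyclic stages, should return to the route at 26.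

Step 8. A second C–O coupling may convert the bromo enol ether into a ketene acetal, or the ortho-substituted phenol may couple too slowly at the temperature the dibromoalkene tolerates. The fallback sets out from 3 and 14 and makes the alkyne from a ketone instead. Chloromethyllithium (ICH2Cl, MeLi·LiBr, THF, −78 °C) adds to 3 to give (3S)-1-chloro-3,7-dimethyloct-6-en-2-ol F3, and Dess–Martin oxidation gives (3S)-1-chloro-3,7-dimethyloct-6-en-2-one F4. Alkylation of 14 (K2CO3, NaI, acetone) gives the aryloxymethyl ketone F5. Enolization on the oxygen-bearing side and triflation (LiN(SiMe3)2, PhNTf2, THF, −78 °C) give the enol triflate F6, and elimination (t-BuOK, THF, −78 °C) should return to the route at 16.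

Step 7. The thiolate may also attack the MOM acetal, or demethylation of the electron-rich, ortho-substituted ether may be slow. The fallback sets out from 12 and differentiates the two oxygens by sterics instead. Oxidation ((NH4)2Ce(NO3)6, MeCN/H2O, 0 °C) gives 2-methyl-5-[(2S)-6-methylhept-5-en-2-yl]cyclohexa-2,5-diene-1,4-dione F7, and reduction (Na2S2O4, Et2O/H2O) gives 2-methyl-5-[(2S)-6-methylhept-5-en-2-yl]benzene-1,4-diol F8. Silylation of the less hindered hydroxyl beside methyl (TIPSCl, imidazole, DMF, 0 °C) gives the mono-silyl ether F9, and MOM protection of the remaining hydroxyl (NaH, MOMCl, DMF) gives the silyl MOM diether F10. Bu4NF in THF should then return to the route at 14.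

**Further compounds**

F1 | step 11 | 1,1,1-trifluoro-5-methylhex-5-ene-2,4-dione | CC(=C)C(=O)CC(=O)C(F)(F)F
F2 | step 11 | 1-diazo-3-methylbut-3-en-2-one | CC(=C)C(=O)C=[N+]=[N-]
F3 | step 8 | (3S)-1-chloro-3,7-dimethyloct-6-en-2-ol (C2 epimers) | CC(C)=CCC[C@H](C)C(O)CCl
F4 | step 8 | (3S)-1-chloro-3,7-dimethyloct-6-en-2-one | CC(C)=CCC[C@H](C)C(=O)CCl
F5 | step 8 | (3S)-1-{4-(methoxymethoxy)-2-methyl-5-[(2S)-6-methylhept-5-en-2-yl]phenoxy}-3,7-dimethyloct-6-en-2-one | CC(C)=CCC[C@H](C)c1cc(OCC(=O)[C@@H](C)CCC=C(C)C)c(C)cc1OCOC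
F6 | step 8 | (3S)-1-{4-(methoxymethoxy)-2-methyl-5-[(2S)-6-methylhept-5-en-2-yl]phenoxy}-3,7-dimethylocta-1,6-dien-2-yl trifluoromethanesulfonate | CC(C)=CCC[C@H](C)c1cc(OC=C(OS(=O)(=O)C(F)(F)F)[C@@H](C)CCC=C(C)C)c(C)cc1OCOC
F7 | step 7 | 2-methyl-5-[(2S)-6-methylhept-5-en-2-yl]cyclohexa-2,5-diene-1,4-dione | CC(C)=CCC[C@H](C)C1=CC(=O)C(C)=CC1=O
F8 | step 7 | 2-methyl-5-[(2S)-6-methylhept-5-en-2-yl]benzene-1,4-diol | CC(C)=CCC[C@H](C)c1cc(O)c(C)cc1O
F9 | step 7 | 5-methyl-2-[(2S)-6-methylhept-5-en-2-yl]-4-{[tri(propan-2-yl)silyl]oxy}phenol | CC(C)=CCC[C@H](C)c1cc(O[Si](C(C)C)(C(C)C)C(C)C)c(C)cc1O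
F10 | step 7 | [4-(methoxymethoxy)-2-methyl-5-[(2S)-6-methylhept-5-en-2-yl]phenoxy]tri(propan-2-yl)silane | CC(C)=CCC[C@H](C)c1cc(O[Si](C(C)C)(C(C)C)C(C)C)c(C)cc1OCOC
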